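**Plan**
- Cuts: the oxolane C2–aryl bond (arylzinc onto a 2-sulfonyl oxolane), then the ring bond O1–C2 (lactol from a masked aldehyde), then C2–C3 and C4–C5 together. Each arm is cut at O–C8 (lactate) and C7–aryl (Grignard).
- Enabling feature: the chain C2–C3–C4–C5 of the oxolane, with aryls on C2 and C5 and trans methyls on C3 and C4, is a butenolide in disguise. C3 is its β-carbon, C4 its α-carbon, the two methyls are its acetal and carbonyl carbons at a higher oxidation level, C2 is a formyl anion (dithiane) and C5 an aryl aldehyde carbon.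
- Forward: arm bromide 9 is made once and used twice (as aldehyde 11 and as arylzinc 25). Dithiane 12, butenolide 13 and 11 are joined in one flask without ring closure, and the lactone template is reduced to two methyls. The oxolane closes late as lactol 22 (O1–C2), and the second aryl enters last.
- Stereochemistry: C8/C8′ come from ethyl (S)-lactate with Mitsunobu inversion and C7/C7′ from Felkin–Anh hydride delivery. C3 and C4 come from the single acetal centre of the l-menthyloxy butenolide, C5 from the chair aldol, and C2 from addition to the oxocarbenium ion anti to the C5 aryl.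

Key step: step 7

Remark: the SMILES is read as the C2-symmetric (2R,3S,4S,5R)-oxolane (2,3-cis, 3,4-trans, 4,5-cis) carrying two (1R,2R)-threo arms, so one arm building block serves both halves. Locants: oxolane O1, C2–C5; arm carbinol C7, arm ether carbon C8. Ar* = 3-methoxy-4-{[(1R,2R)-1-(3,4-dimethoxyphenyl)-1-(triisopropylsilyloxy)propan-2-yl]oxy}phenyl.

**Route**

Step 1
Reactants: 1 4-bromo-2-methoxyphenol; 2 ethyl (S)-lactate
Product: 3 ethyl (2R)-2-(4-bromo-2-methoxyphenoxy)propanoate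
Conditions: PPh3, DIAD, THF, 0 °C to rt
Reagents that add atoms: none
Why: Mitsunobu etherification of a phenol with a secondary α-hydroxy ester is an SN2 displacement of the oxyphosphonium group and should invert the S lactate centre cleanly to the R aryloxy centre (future C8).

Step 2
Reactants: 3 ethyl (2R)-2-(4-bromo-2-methoxyphenoxy)propanoate
Product: 4 (2R)-2-(4-bromo-2-methoxyphenoxy)-N-methoxy-N-methylpropanamide
Conditions: MeNH(OMe)·HCl, iPrMgCl, THF, −20 °C
Reagents that add atoms: N,O-dimethylhydroxylamine hydrochloride, CNOC.Cl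
Why: Weinreb amide formation by ester aminolysis with the chloromagnesium amide is fast at −20 °C, where neither the α-stereocentre nor the electron-rich aryl bromide should be touched.

Step 3
Reactants: 4 (2R)-2-(4-bromo-2-methoxyphenoxy)-N-methoxy-N-methylpropanamide; 5 4-bromo-1,2-dimethoxybenzene
Product: 7 (2R)-2-(4-bromo-2-methoxyphenoxy)-1-(3,4-dimethoxyphenyl)propan-1-one, via 3,4-dimethoxyphenylmagnesium bromide 6 (not isolated)
Conditions: 5, Mg, THF, 40 °C; solution of 6 added to 4, THF, −20 to 0 °C; cold 1 M HCl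
Reagents that add atoms: none
Why: Grignard acylation through a Weinreb amide stops at the ketone because the chelated tetrahedral magnesium adduct survives until the cold acidic quench, which also keeps the α-aryloxy centre away from base.

Step 4
Reactants: 7 (2R)-2-(4-bromo-2-methoxyphenoxy)-1-(3,4-dimethoxyphenyl)propan-1-one
Product: 8 (1R,2R)-2-(4-bromo-2-methoxyphenoxy)-1-(3,4-dimethoxyphenyl)propan-1-ol
Conditions: LiBH(sBu)3, THF, −78 °C; then H2O
Reagents that add atoms: none
Why: Diastereoselective ketone reduction under polar Felkin–Anh control: the bulky, poorly chelating hydride should attack anti to the perpendicular aryloxy group and past the small hydrogen, giving the 1R carbinol threo to C8.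

Step 5
Reactants: 8 (1R,2R)-2-(4-bromo-2-methoxyphenoxy)-1-(3,4-dimethoxyphenyl)propan-1-ol
Product: 9 [(1R,2R)-2-(4-bromo-2-methoxyphenoxy)-1-(3,4-dimethoxyphenyl)propoxy]tri(propan-2-yl)silane
Conditions: TIPSOTf, 2,6-lutidine, CH2Cl2, 0 °C to rt
Reagents that add atoms: triisopropylsilyl trifluoromethanesulfonate, CC(C)[Si](OS(=O)(=O)C(F)(F)F)(C(C)C)C(C)C
Why: Silylation of a hindered secondary alcohol with a silyl triflate and a hindered base gives a TIPS ether that should survive the organometallic, hydride, buffered HF and mild acid conditions that follow.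

Step 6
Reactants: 9 [(1R,2R)-2-(4-bromo-2-methoxyphenoxy)-1-(3,4-dimethoxyphenyl)propoxy]tri(propan-2-yl)silane
Product: 11 4-{[(1R,2R)-1-(3,4-dimethoxyphenyl)-1-(triisopropylsilyloxy)propan-2-yl]oxy}-3-methoxybenzaldehyde, via aryllithium 10 (not isolated)
Conditions: n-BuLi, THF, −78 °C; DMF, −78 to 0 °C; H2O
Reagents that add atoms: N,N-dimethylformamide, CN(C)C=O
Why: Bromine–lithium exchange outruns any deprotonation at −78 °C, and formylation of the aryllithium with DMF (Bouveault-type) releases the aldehyde only on aqueous work-up.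

Step 7
Reactants: 12 1,3-dithiane; 13 (5R)-5-[(1R,2S,5R)-menthyloxy]furan-2(5H)-one; 11 4-{[(1R,2R)-1-(3,4-dimethoxyphenyl)-1-(triisopropylsilyloxy)propan-2-yl]oxy}-3-methoxybenzaldehyde
Product: 16 (3S,4R,5R)-4-(1,3-dithian-2-yl)-3-[(R)-Ar*(hydroxy)methyl]-5-[(1R,2S,5R)-menthyloxy]oxolan-2-one, via 2-lithio-1,3-dithiane 14 (not isolated), via lithium lactone enolate 15 (not isolated)
Conditions: 12, n-BuLi, THF, −30 °C; 13, −78 °C; 11, −78 °C; AcOH, −78 °C
Reagents that add atoms: none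
Why: 2-Lithio-1,3-dithiane 14 adds in conjugate fashion to the β-carbon of 13 on the face opposite the menthyloxy group (future bond C2–C3), and lithium enolate 15 is intercepted at its α-carbon by aldehyde 11 anti to the new dithianyl group (future bond C4–C5); this is a tandem Michael addition–aldol reaction of the kind established for lithiated dithianes, 5-alkoxybutenolides and aromatic aldehydes. No ring is closed, since the lactone serves only as a template that is reduced away in steps 9 to 11. The future C3 is controlled by the acetal stereocentre of 13, the future C4 by the adjacent dithianyl group (trans), and the carbinol C5 by the lithium-bridged Zimmerman–Traxler chair of the ring-locked enolate (OLi trans to the β-carbon) with the aryl group equatorial, which leads to the anti aldol and hence the R carbinol. The step needs 1,4- over 1,2-addition, which the soft sulfur-stabilised anion and the strongly activated alkoxybutenolide should secure, and anti,anti induction around the ring, which the menthyloxy group secures. It also needs anti simple diastereoselection at the carbinol, the least secure element, which is why the reaction is run in THF without a polar cosolvent and quenched cold with acetic acid before any retro-aldol equilibration.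

Step 8
Reactants: 16 (3S,4R,5R)-4-(1,3-dithian-2-yl)-3-[(R)-Ar*(hydroxy)methyl]-5-[(1R,2S,5R)-menthyloxy]oxolan-2-one
Product: 17 (3S,4R,5R)-4-(1,3-dithian-2-yl)-3-[(R)-Ar*(triethylsilyloxy)methyl]-5-[(1R,2S,5R)-menthyloxy]oxolan-2-one
Conditions: TESOTf, 2,6-lutidine, CH2Cl2, −78 °C
Reagents that add atoms: triethylsilyl trifluoromethanesulfonate, CC[Si](CC)(CC)OS(=O)(=O)C(F)(F)F
Why: Silylation with a silyl triflate under non-nucleophilic, weakly basic conditions should cap the β-hydroxy lactone without retro-aldol cleavage, and TES is chosen because it can later be removed beside TIPS.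

Step 9
Reactants: 17 (3S,4R,5R)-4-(1,3-dithian-2-yl)-3-[(R)-Ar*(triethylsilyloxy)methyl]-5-[(1R,2S,5R)-menthyloxy]oxolan-2-one
Product: 18 (2R,3R)-2-[(R)-Ar*(triethylsilyloxy)methyl]-3-(1,3-dithian-2-yl)butane-1,4-diol
Conditions: LiAlH4, THF, 0 °C to rt; aq. potassium sodium tartrate
Reagents that add atoms: none
Why: Hydride reduction of the acetal-bearing lactone with LiAlH4 opens the ring, the exposed hemiacetal expels menthoxide, and both carbonyl carbons should end as CH2OH while the dithiane and both silyl ethers are inert.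

Step 10
Reactants: 18 (2R,3R)-2-[(R)-Ar*(triethylsilyloxy)methyl]-3-(1,3-dithian-2-yl)butane-1,4-diol
Product: 19 (2R,3R)-2-[(R)-Ar*(triethylsilyloxy)methyl]-3-(1,3-dithian-2-yl)butane-1,4-diyl dimethanesulfonate
Conditions: MsCl, Et3N, CH2Cl2, −20 °C; used crude
Reagents that add atoms: methanesulfonyl chloride, CS(=O)(=O)Cl
Why: Sulfonate ester formation on both primary alcohols through the sulfene is fast at −20 °C and should outrun cyclic ether formation from a mono-mesylate.

Step 11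
Reactants: 19 (2R,3R)-2-[(R)-Ar*(triethylsilyloxy)methyl]-3-(1,3-dithian-2-yl)butane-1,4-diyl dimethanesulfonate
Product: 20 2-[(2S,3S,4R)-4-Ar*-3-methyl-4-(triethylsilyloxy)butan-2-yl]-1,3-dithiane
Conditions: LiBHEt3, THF, 0 °C to rt
Reagents that add atoms: none
Why: SN2 hydride displacement of primary sulfonates by LiBHEt3, the most nucleophilic common hydride, should turn both β-branched CH2OMs groups into the C3 and C4 methyls without touching a stereocentre.

Step 12
Reactants: 20 2-[(2S,3S,4R)-4-Ar*-3-methyl-4-(triethylsilyloxy)butan-2-yl]-1,3-dithiane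
Product: 21 (1R,2S,3S)-1-Ar*-3-(1,3-dithian-2-yl)-2-methylbutan-1-ol
Conditions: HF·pyridine, pyridine, THF, 0 °C
Reagents that add atoms: none
Why: Selective desilylation: buffered HF cleaves a triethylsilyl ether far faster than a triisopropylsilyl ether, so only the C5 hydroxyl should be freed.

Step 13
Reactants: 21 (1R,2S,3S)-1-Ar*-3-(1,3-dithian-2-yl)-2-methylbutan-1-ol
Product: 22 (3S,4S,5R)-5-Ar*-3,4-dimethyloxolan-2-ol (anomeric mixture)
Conditions: MeI, CaCO3, MeCN/H2O, 45 °C
Reagents that add atoms: water, O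
Why: Alkylative dithiane hydrolysis (S-methylation, thionium ion, hydrolysis) under neutral buffered conditions spares the electron-rich arenes and the TIPS ether, and the released aldehyde is captured at once by the C5 hydroxyl as the five-membered lactol (5-exo-trig hemiacetalisation), which shields the α-centre C3.

Step 14
Reactants: 22 (3S,4S,5R)-5-Ar*-3,4-dimethyloxolan-2-ol
Product: 23 (3S,4S,5R)-2-(benzenesulfonyl)-5-Ar*-3,4-dimethyloxolane (anomeric mixture)
Conditions: PhSO2H, CaCl2, CH2Cl2, rt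
Reagents that add atoms: benzenesulfinic acid, OS(=O)c1ccccc1
Why: Lactol-to-anomeric-sulfone exchange: the mildly acidic sulfinic acid ionises the lactol to the oxocarbenium ion, which is trapped at sulfur while CaCl2 takes up the water, conditions mild enough for the benzylic silyl ether.

Step 15
Reactants: 23 (3S,4S,5R)-2-(benzenesulfonyl)-5-Ar*-3,4-dimethyloxolane; 9 [(1R,2R)-2-(4-bromo-2-methoxyphenoxy)-1-(3,4-dimethoxyphenyl)propoxy]tri(propan-2-yl)silane
Product: 26 (2R,3S,4S,5R)-2,5-bis(Ar*)-3,4-dimethyloxolane, via arylmagnesium bromide 24 (not isolated), via arylzinc bromide 25 (not isolated)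
Conditions: 9 (excess), Mg turnings, LiCl, THF, rt to 40 °C; ZnBr2, THF, 0 °C to rt; then 23, THF, rt
Reagents that add atoms: none
Why: Nucleophilic substitution of a 2-sulfonyl cyclic ether by an arylzinc reagent made from the Grignard reagent and ZnBr2: the zinc Lewis acid ionises the sulfone to the oxocarbenium ion, and aryl transfer should occur by inside attack on the envelope with the C3 methyl pseudoequatorial, on the face opposite the C4 methyl and the C5 aryl, so the new aryl is trans to the C5 aryl and cis to the C3 methyl (2R).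

Step 16
Reactants: 26 (2R,3S,4S,5R)-2,5-bis(Ar*)-3,4-dimethyloxolane
Product: 27 (2R,3S,4S,5R)-2,5-bis{4-[(1R,2R)-1-(3,4-dimethoxyphenyl)-1-hydroxypropan-2-yl]oxy-3-methoxyphenyl}-3,4-dimethyloxolane
Conditions: Bu4NF, THF, rt to 40 °C
Reagents that add atoms: none
Why: Fluoride-mediated cleavage of both triisopropylsilyl ethers is driven by Si–F bond formation and should leave all ether, benzylic and ring stereocentres untouched.

**Compound list**
1 | 4-bromo-2-methoxyphenol | Oc1ccc(Br)cc1OC | starting material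
2 | ethyl (S)-lactate | C[C@H](O)C(=O)OCC | starting material
3 | ethyl (2R)-2-(4-bromo-2-methoxyphenoxy)propanoate | Brc1ccc(O[C@H](C)C(=O)OCC)c(OC)c1 | intermediate
4 | (2R)-2-(4-bromo-2-methoxyphenoxy)-N-methoxy-N-methylpropanamide | Brc1ccc(O[C@H](C)C(=O)N(C)OC)c(OC)c1 | intermediate
5 | 4-bromo-1,2-dimethoxybenzene (4-bromoveratrole) | COc1ccc(Br)cc1OC | starting material
6 | 3,4-dimethoxyphenylmagnesium bromide | COc1ccc([Mg]Br)cc1OC | intermediate
7 | (2R)-2-(4-bromo-2-methoxyphenoxy)-1-(3,4-dimethoxyphenyl)propan-1-one | Brc1ccc(O[C@H](C)C(=O)c2ccc(OC)c(OC)c2)c(OC)c1 | intermediate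
8 | (1R,2R)-2-(4-bromo-2-methoxyphenoxy)-1-(3,4-dimethoxyphenyl)propan-1-ol | Brc1ccc(O[C@H](C)[C@H](O)c2ccc(OC)c(OC)c2)c(OC)c1 | intermediate
9 | arm bromide, TIPS ether of 8 | Brc1ccc(O[C@H](C)[C@H](O[Si](C(C)C)(C(C)C)C(C)C)c2ccc(OC)c(OC)c2)c(OC)c1 | intermediate
10 | aryllithium from 9 (Li in place of Br) | [Li]c1ccc(O[C@H](C)[C@H](O[Si](C(C)C)(C(C)C)C(C)C)c2ccc(OC)c(OC)c2)c(OC)c1 | intermediate
11 | arm aldehyde, 4-{[(1R,2R)-1-(3,4-dimethoxyphenyl)-1-(triisopropylsilyloxy)propan-2-yl]oxy}-3-methoxybenzaldehyde | O=Cc1ccc(O[C@H](C)[C@H](O[Si](C(C)C)(C(C)C)C(C)C)c2ccc(OC)c(OC)c2)c(OC)c1 | intermediate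
12 | 1,3-dithiane | C1CSCSC1 | starting material
13 | (5R)-5-[(1R,2S,5R)-menthyloxy]furan-2(5H)-one | O=C1C=C[C@H](O[C@@H]2C[C@H](C)CC[C@H]2C(C)C)O1 | starting material
14 | 2-lithio-1,3-dithiane | [Li]C1SCCCS1 | intermediate
15 | lithium (4R,5R)-4-(1,3-dithian-2-yl)-5-(l-menthyloxy)-4,5-dihydrofuran-2-olate | [Li]OC1=C[C@@H](C2SCCCS2)[C@H](O[C@@H]3C[C@H](C)CC[C@H]3C(C)C)O1 | intermediate
16 | tandem adduct, (3S,4R,5R)-4-(1,3-dithian-2-yl)-3-[(R)-Ar*(hydroxy)methyl]-5-(l-menthyloxy)oxolan-2-one | S1CCCSC1[C@H]2[C@H](O[C@@H]3C[C@H](C)CC[C@H]3C(C)C)OC(=O)[C@@H]2[C@@H](O)c4ccc(O[C@H](C)[C@H](O[Si](C(C)C)(C(C)C)C(C)C)c5ccc(OC)c(OC)c5)c(OC)c4 | intermediate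
17 | triethylsilyl ether of 16 | S1CCCSC1[C@H]2[C@H](O[C@@H]3C[C@H](C)CC[C@H]3C(C)C)OC(=O)[C@@H]2[C@@H](O[Si](CC)(CC)CC)c4ccc(O[C@H](C)[C@H](O[Si](C(C)C)(C(C)C)C(C)C)c5ccc(OC)c(OC)c5)c(OC)c4 | intermediate
18 | (2R,3R)-2-[(R)-Ar*(triethylsilyloxy)methyl]-3-(1,3-dithian-2-yl)butane-1,4-diol | S1CCCSC1[C@@H](CO)[C@H](CO)[C@@H](O[Si](CC)(CC)CC)c4ccc(O[C@H](C)[C@H](O[Si](C(C)C)(C(C)C)C(C)C)c5ccc(OC)c(OC)c5)c(OC)c4 | intermediate
19 | bis-mesylate of 18 | S1CCCSC1[C@@H](COS(C)(=O)=O)[C@H](COS(C)(=O)=O)[C@@H](O[Si](CC)(CC)CC)c4ccc(O[C@H](C)[C@H](O[Si](C(C)C)(C(C)C)C(C)C)c5ccc(OC)c(OC)c5)c(OC)c4 | intermediate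
20 | 2-[(2S,3S,4R)-4-Ar*-3-methyl-4-(triethylsilyloxy)butan-2-yl]-1,3-dithiane | S1CCCSC1[C@@H](C)[C@H](C)[C@@H](O[Si](CC)(CC)CC)c4ccc(O[C@H](C)[C@H](O[Si](C(C)C)(C(C)C)C(C)C)c5ccc(OC)c(OC)c5)c(OC)c4 | intermediate
21 | (1R,2S,3S)-1-Ar*-3-(1,3-dithian-2-yl)-2-methylbutan-1-ol | S1CCCSC1[C@@H](C)[C@H](C)[C@@H](O)c4ccc(O[C@H](C)[C@H](O[Si](C(C)C)(C(C)C)C(C)C)c5ccc(OC)c(OC)c5)c(OC)c4 | intermediate
22 | (3S,4S,5R)-5-Ar*-3,4-dimethyloxolan-2-ol, anomeric mixture | OC1O[C@@H](c2ccc(O[C@H](C)[C@H](O[Si](C(C)C)(C(C)C)C(C)C)c3ccc(OC)c(OC)c3)c(OC)c2)[C@@H](C)[C@@H]1C | intermediate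
23 | (3S,4S,5R)-2-(benzenesulfonyl)-5-Ar*-3,4-dimethyloxolane, anomeric mixture | O=S(=O)(c1ccccc1)C2O[C@@H](c3ccc(O[C@H](C)[C@H](O[Si](C(C)C)(C(C)C)C(C)C)c4ccc(OC)c(OC)c4)c(OC)c3)[C@@H](C)[C@@H]2C | intermediate
24 | arylmagnesium bromide from 9 (MgBr in place of Br) | Br[Mg]c1ccc(O[C@H](C)[C@H](O[Si](C(C)C)(C(C)C)C(C)C)c2ccc(OC)c(OC)c2)c(OC)c1 | intermediate
25 | arylzinc bromide from 24 (ZnBr in place of MgBr) | Br[Zn]c1ccc(O[C@H](C)[C@H](O[Si](C(C)C)(C(C)C)C(C)C)c2ccc(OC)c(OC)c2)c(OC)c1 | intermediate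
26 | bis(triisopropylsilyl) ether of the target, (2R,3S,4S,5R)-2,5-bis(Ar*)-3,4-dimethyloxolane | COc1ccc([C@@H](O[Si](C(C)C)(C(C)C)C(C)C)[C@@H](C)Oc2ccc([C@@H]3O[C@@H](c4ccc(O[C@H](C)[C@H](O[Si](C(C)C)(C(C)C)C(C)C)c5ccc(OC)c(OC)c5)c(OC)c4)[C@@H](C)[C@@H]3C)cc2OC)cc1OC | intermediate
27 | CNP0116650.3, (2R,3S,4S,5R)-2,5-bis{4-[(1R,2R)-1-(3,4-dimethoxyphenyl)-1-hydroxypropan-2-yl]oxy-3-methoxyphenyl}-3,4-dimethyloxolane | COc1ccc([C@@H](O)[C@@H](C)Oc2ccc([C@@H]3O[C@@H](c4ccc(O[C@H](C)[C@H](O)c5ccc(OC)c(OC)c5)c(OC)c4)[C@@H](C)[C@@H]3C)cc2OC)cc1OC | target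

**Count**
Total steps: 16. Longest linear sequence: 16 steps (1 → 3 → 4 → 7 → 8 → 9 → 11 → 16 → 17 → 18 → 19 → 20 → 21 → 22 → 23 → 26 → 27); a second portion of 9 re-enters in step 15.

**Steps most likely to fail**

Risk 1, step 7. The aldol capture may show weak simple diastereoselection, so that the carbinol forms as both epimers, because the lithium-bridged chair is only loosely organised. The fallback replaces substrate control at this centre by reagent control. It sets out from crude 16 that contains the S-carbinol epimer of 16 F1. Dess–Martin periodinane (NaHCO3, CH2Cl2) should convert both epimers into one 3-aroyl lactone F2, whose C3 centre stays trans to the dithianyl group because that is the position of the enolisation equilibrium. Corey–Bakshi–Shibata reduction of F2 (BH3·SMe2, (S)-2-methyl-CBS-oxazaborolidine, THF, −20 °C), with the aryl group as the large substituent, should then deliver the R carbinol, and the route is rejoined at 16.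

Risk 2, step 15. Magnesium insertion or transmetalation may be incomplete, the bulky silyloxy-bearing arylzinc may capture the oxocarbenium ion slowly, or facial selectivity may erode. The fallback uses a small aryl donor and builds the second arm afterwards. It sets out from 23. (4-Benzyloxy-3-methoxyphenyl)magnesium bromide F3, made from commercial 1-(benzyloxy)-4-bromo-2-methoxybenzene (COc1cc(Br)ccc1OCc1ccccc1) and Mg, is treated with ZnBr2 to give (4-benzyloxy-3-methoxyphenyl)zinc bromide F4, which should add to 23 with the same facial preference to give the benzyl-protected 2-aryl oxolane F5. Hydrogenolysis (H2, Pd on carbon, EtOAc) should free the phenol F6. The chemistry of steps 1 to 4 is then repeated on F6: Mitsunobu reaction with 2 gives the lactate ether F7, amidation gives the Weinreb amide F8, addition of Grignard reagent 6 (made again from 5 and Mg) gives the aryl ketone F9, and LiBH(sBu)3 gives the mono-silylated threo alcohol F10. The conditions of step 16 applied to F10 rejoin the route at 27.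

Risk 3, step 11 (with step 10). A dithiane sulfur may be alkylated intramolecularly by the mesyloxymethyl group on C4 (five-membered sulfonium), or hydride may attack at sulfur and return the alcohol, so that the methyls are not formed cleanly. The fallback exchanges the sulfur acetal for an oxygen acetal before the hydride steps. It sets out from 17. Hg(ClO4)2, CaCO3 in MeOH/THF should give the dimethyl acetal lactone F11. LiAlH4 then gives the acetal diol F12, MsCl/Et3N the acetal bis-mesylate F13, and LiBHEt3 the 3,4-dimethyl acetal F14. AcOH/THF/H2O at 40 °C should remove the triethylsilyl group and hydrolyse the acetal in one operation, and the route is rejoined at lactol 22.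

**Further compounds**
F1 | step 7 | S-carbinol epimer of 16 | S1CCCSC1[C@H]2[C@H](O[C@@H]3C[C@H](C)CC[C@H]3C(C)C)OC(=O)[C@@H]2[C@H](O)c4ccc(O[C@H](C)[C@H](O[Si](C(C)C)(C(C)C)C(C)C)c5ccc(OC)c(OC)c5)c(OC)c4
F2 | step 7 | 3-aroyl lactone, (3S,4R,5R)-3-(Ar*-carbonyl)-4-(1,3-dithian-2-yl)-5-(l-menthyloxy)oxolan-2-one | S1CCCSC1[C@H]2[C@H](O[C@@H]3C[C@H](C)CC[C@H]3C(C)C)OC(=O)[C@@H]2C(=O)c4ccc(O[C@H](C)[C@H](O[Si](C(C)C)(C(C)C)C(C)C)c5ccc(OC)c(OC)c5)c(OC)c4
F3 | step 15 | (4-benzyloxy-3-methoxyphenyl)magnesium bromide | COc1cc([Mg]Br)ccc1OCc2ccccc2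
F4 | step 15 | (4-benzyloxy-3-methoxyphenyl)zinc bromide | COc1cc([Zn]Br)ccc1OCc2ccccc2
F5 | step 15 | (2R,3S,4S,5R)-2-(4-benzyloxy-3-methoxyphenyl)-5-Ar*-3,4-dimethyloxolane | c1ccccc1COc2ccc([C@@H]3O[C@@H](c4ccc(O[C@H](C)[C@H](O[Si](C(C)C)(C(C)C)C(C)C)c5ccc(OC)c(OC)c5)c(OC)c4)[C@@H](C)[C@@H]3C)cc2OC
F6 | step 15 | phenol, (2R,3S,4S,5R)-2-(4-hydroxy-3-methoxyphenyl)-5-Ar*-3,4-dimethyloxolane | Oc1ccc([C@@H]2O[C@@H](c3ccc(O[C@H](C)[C@H](O[Si](C(C)C)(C(C)C)C(C)C)c4ccc(OC)c(OC)c4)c(OC)c3)[C@@H](C)[C@@H]2C)cc1OC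
F7 | step 15 | lactate ether of F6, ethyl (2R)-2-aryloxypropanoate | CCOC(=O)[C@@H](C)Oc1ccc([C@@H]2O[C@@H](c3ccc(O[C@H](C)[C@H](O[Si](C(C)C)(C(C)C)C(C)C)c4ccc(OC)c(OC)c4)c(OC)c3)[C@@H](C)[C@@H]2C)cc1OC
F8 | step 15 | Weinreb amide from F7 | CON(C)C(=O)[C@@H](C)Oc1ccc([C@@H]2O[C@@H](c3ccc(O[C@H](C)[C@H](O[Si](C(C)C)(C(C)C)C(C)C)c4ccc(OC)c(OC)c4)c(OC)c3)[C@@H](C)[C@@H]2C)cc1OC
F9 | step 15 | aryl ketone from F8, (2R)-2-aryloxy-1-(3,4-dimethoxyphenyl)propan-1-one | COc1ccc(C(=O)[C@@H](C)Oc2ccc([C@@H]3O[C@@H](c4ccc(O[C@H](C)[C@H](O[Si](C(C)C)(C(C)C)C(C)C)c5ccc(OC)c(OC)c5)c(OC)c4)[C@@H](C)[C@@H]3C)cc2OC)cc1OC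
F10 | step 15 | mono-triisopropylsilyl ether of the target | COc1ccc([C@@H](O)[C@@H](C)Oc2ccc([C@@H]3O[C@@H](c4ccc(O[C@H](C)[C@H](O[Si](C(C)C)(C(C)C)C(C)C)c5ccc(OC)c(OC)c5)c(OC)c4)[C@@H](C)[C@@H]3C)cc2OC)cc1OC
F11 | step 11 | dimethyl acetal lactone, 17 with CH(OMe)2 in place of the dithianyl group | COC(OC)[C@H]2[C@H](O[C@@H]3C[C@H](C)CC[C@H]3C(C)C)OC(=O)[C@@H]2[C@@H](O[Si](CC)(CC)CC)c4ccc(O[C@H](C)[C@H](O[Si](C(C)C)(C(C)C)C(C)C)c5ccc(OC)c(OC)c5)c(OC)c4
F12 | step 11 | acetal diol, 18 with CH(OMe)2 in place of the dithianyl group | COC(OC)[C@@H](CO)[C@H](CO)[C@@H](O[Si](CC)(CC)CC)c1ccc(O[C@H](C)[C@H](O[Si](C(C)C)(C(C)C)C(C)C)c2ccc(OC)c(OC)c2)c(OC)c1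
F13 | step 11 | acetal bis-mesylate, 19 with CH(OMe)2 in place of the dithianyl group | COC(OC)[C@@H](COS(C)(=O)=O)[C@H](COS(C)(=O)=O)[C@@H](O[Si](CC)(CC)CC)c1ccc(O[C@H](C)[C@H](O[Si](C(C)C)(C(C)C)C(C)C)c2ccc(OC)c(OC)c2)c(OC)c1
F14 | step 11 | 3,4-dimethyl acetal, 20 with CH(OMe)2 in place of the dithianyl group | COC(OC)[C@@H](C)[C@H](C)[C@@H](O[Si](CC)(CC)CC)c1ccc(O[C@H](C)[C@H](O[Si](C(C)C)(C(C)C)C(C)C)c2ccc(OC)c(OC)c2)c(OC)c1
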